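**Retrosynthetic overview**

1. Target ⇐ conjugate reduction of the C4=C5 arm of a cross-conjugated dienone (C5 then set thermodynamically) ⇐ O-methylation at O7 ⇐ dienone with rings A, B and C in place.
2. Dienone ⇐ ring contraction with dearomatization: the six-membered dioxane ring O1–C2–C3–O7–C7–C7a of a 2-aryl-3-methyl-1,4-benzodioxan-8-ol gives up O7/C7 and takes in C3a (C3–O7 broken, C3–C3a made) to become ring C (O1–C2–C3–C3a–C7a).
3. Benzodioxane ⇐ para-Claisen (allyl from O6 to C3a) ⇐ Mitsunobu ring closure O1–C2 (inversion) ⇐ Baeyer–Villiger unmasking of O1 ⇐ Mitsunobu etherification O7–C3 of an O6-allyl salicylaldehyde with a lactate-derived aryl carbinol.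
4. Enabling feature: C3a is ortho to O1 and para to the C6 oxygen, so ring B at the dienone level (C6=O, C7=C7a–O1) is the keto form of a phenol alkylated at its para carbon; C3 is benzylic to ring A, so its bond to a ring-B oxygen can ionize. C2 (bought as ethyl (S)-lactate) relays C3 and C3a in that one event and C5 afterwards.
5. Ring order: rings A and B (aromatic) are bought; the dioxane ring is closed on ring B and then contracted to ring C as ring B is dearomatized.

Key step: step 8

Remark on numbering: target numbering (O1, C2, C3, C3a, C4 to C7, C7a; O6 and O7 are the oxygens on C6 and C7; ring A = trimethoxyphenyl, ring B = carbocycle, ring C = dihydrofuran) is used for every intermediate.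
Assumption: the carbon that becomes C3 is carried as a mixture of both epimers until step 8, where it is ionized; it is left without a stereodescriptor in the SMILES of those compounds.
Assumption (one fallback only): the enantiomer of the epoxidation catalyst is the one that gives the 2S epoxide, expected to be the (R,R) form by analogy with cis-β-methylstyrene.

**Route**

Step 1
Reactants: 1 ethyl (S)-lactate
Product: 2 ethyl (2S)-2-[(tert-butyldimethylsilyl)oxy]propanoate
Conditions: TBSCl, imidazole, DMF, rt
Reagents that add atoms: tert-butyldimethylsilyl chloride (TBSCl), CC(C)(C)[Si](C)(C)Cl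
Why: Silyl ether formation on the secondary alcohol; C2 is not touched, so the (S) configuration bought with the lactate is kept.

Step 2
Reactants: 2 ethyl (2S)-2-[(tert-butyldimethylsilyl)oxy]propanoate; 3 3,4,5-trimethoxyphenylmagnesium bromide
Product: 5 (2S)-2-[(tert-butyldimethylsilyl)oxy]-1-(3,4,5-trimethoxyphenyl)propan-1-ol (both C1 epimers), via (2S)-2-[(tert-butyldimethylsilyl)oxy]propanal 4 (not isolated)
Conditions: iBu2AlH (1.05 equiv), CH2Cl2, −78 °C; then 3 (THF), −78 → 0 °C; aq. potassium sodium tartrate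
Reagents that add atoms: none
Why: Partial reduction of the ester stops at the aluminium hemiacetal at −78 °C and the aldehyde it releases is taken at once by the aryl Grignard reagent (one-pot reduction/Grignard addition), so the epimerizable α-silyloxy aldehyde is never handled; the new carbinol centre may form unselectively because it is ionized in step 8.

Step 3
Reactants: 6 2,3-dihydroxy-4-methoxybenzaldehyde; 7 allyl bromide
Product: 8 3-(allyloxy)-2-hydroxy-4-methoxybenzaldehyde
Conditions: NaH (2.1 equiv), DMSO, rt; then 7 (1.0 equiv)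
Reagents that add atoms: none
Why: Williamson ether synthesis on the dianion: the 2-oxide is deactivated by conjugation with and chelation to the formyl group, so the 3-oxide (the future O6) should take the single equivalent of allyl bromide.

Step 4
Reactants: 8 3-(allyloxy)-2-hydroxy-4-methoxybenzaldehyde; 5 (2S)-2-[(tert-butyldimethylsilyl)oxy]-1-(3,4,5-trimethoxyphenyl)propan-1-ol
Product: 9 3-(allyloxy)-2-{[(2S)-2-[(tert-butyldimethylsilyl)oxy]-1-(3,4,5-trimethoxyphenyl)propyl]oxy}-4-methoxybenzaldehyde (both epimers at the benzylic carbon)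
Conditions: PPh3, DIAD, toluene, 0 °C → rt
Reagents that add atoms: none
Why: Mitsunobu etherification of the acidic salicylaldehyde-type phenol (the only free OH of 8) with the benzylic carbinol makes the O7–C3 bond; the configuration at this carbon is irrelevant and C2 is untouched.

Step 5
Reactants: 9 3-(allyloxy)-2-{[(2S)-2-[(tert-butyldimethylsilyl)oxy]-1-(3,4,5-trimethoxyphenyl)propyl]oxy}-4-methoxybenzaldehyde
Product: 11 3-(allyloxy)-2-{[(2S)-2-hydroxy-1-(3,4,5-trimethoxyphenyl)propyl]oxy}-4-methoxyphenol, via aryl formate 10 (not isolated)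
Conditions: mCPBA (1.2 equiv), CH2Cl2, 0 °C → rt; then Bu4NF (3 equiv), THF, rt
Reagents that add atoms: 3-chloroperbenzoic acid (mCPBA), OOC(=O)c1cccc(Cl)c1
Why: Baeyer–Villiger oxidation (Dakin-type) of the electron-rich benzaldehyde with aryl migration gives the formate, and fluoride then cleaves both the formate and the silyl ether, unveiling O1–H and C2–OH without touching C2.

Step 6
Reactants: 11 3-(allyloxy)-2-{[(2S)-2-hydroxy-1-(3,4,5-trimethoxyphenyl)propyl]oxy}-4-methoxyphenol
Product: 12 (3R)-8-(allyloxy)-7-methoxy-3-methyl-2-(3,4,5-trimethoxyphenyl)-2,3-dihydro-1,4-benzodioxine (cis and trans)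
Conditions: PPh3, DIAD, THF (0.02 M), 0 °C → rt
Reagents that add atoms: none
Why: Intramolecular Mitsunobu etherification closes the six-membered dioxane ring by SN2 attack of the phenol O1 on C2 (6-exo-tet), inverting C2 from S to R, the configuration of the target; the ring masks the cation precursor C3 and the C7 oxygen together.

Step 7
Reactants: 12 (3R)-8-(allyloxy)-7-methoxy-3-methyl-2-(3,4,5-trimethoxyphenyl)-2,3-dihydro-1,4-benzodioxine
Product: 15 (3R)-5-allyl-7-methoxy-3-methyl-2-(3,4,5-trimethoxyphenyl)-2,3-dihydro-1,4-benzodioxin-8-ol, via ortho-dienone 13 (not isolated), via para-dienone 14 (not isolated)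
Conditions: PhNEt2, 190 °C (sealed tube)
Reagents that add atoms: none
Why: para-Claisen rearrangement: [3,3] shift of the allyl group from O6 to an oxygen-bearing ortho carbon, Cope shift to the free para carbon C3a and tautomerization; both ortho positions are blocked, so only the para position can rearomatize, which also frees the C6 phenol needed in step 8.

Step 8
Reactants: 15 (3R)-5-allyl-7-methoxy-3-methyl-2-(3,4,5-trimethoxyphenyl)-2,3-dihydro-1,4-benzodioxin-8-ol
Product: 17 (2R,3S,3aR)-3a-allyl-7-hydroxy-5-methoxy-2-methyl-3-(3,4,5-trimethoxyphenyl)-3,3a-dihydro-1-benzofuran-6(2H)-one, via ring-opened benzylic cation 16 (not isolated)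
Conditions: SnCl4 (1.1 equiv), CH2Cl2, −78 → 0 °C; aq. NaHCO3
Reagents that add atoms: none
Why: Proposed new method: SnCl4 bound to the C6–OH/C5–OMe pair turns the phenol into a Lewis-acid-assisted Brønsted acid that protonates the neighbouring ring oxygen O7, the benzylic C3–O7 bond of the six-membered dioxane ring ionizes to cation 16, and C3, still tied to C7a through C2–O1, attacks C3a (ipso to the allyl group, ortho to O1, para to the C6 oxygen), so that the O-ring contracts to the five-membered ring C while ring B is dearomatized to the C6 ketone. The closest known reaction types are the Lewis-acid-mediated O-to-C rearrangement of aryl benzyl ethers and O-aryl glycosides and the alkylative ipso-Friedel–Crafts dearomatization of para-substituted phenols. Ring C is closed by a cationic five-membered closure onto the O1–C7a=C3a enol-ether unit of the arene, the geometry of the cyclodehydration of α-aryloxy ketones to benzofurans. C3 is planar in 16, so both C3 epimers of 15 converge; it should be set trans to the C2 methyl group (1,2-strain in the forming envelope), C3a is set in the same bond formation by the aryl group taking the exo position away from ring B, which places it cis to the allyl group, and C2 is not touched and fixes the absolute sense. The step needs C- over O-capture of the cation: return to O7 is reversible and only regenerates 15, whereas 17 is held as a tin chelate of its C6=O/C7–O pair, which should turn a transfer estimated to be nearly thermoneutral into a sink. Closure at any carbon other than C3a is excluded because the three-atom tether from C7a reaches only the ortho positions.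

Step 9
Reactants: 17 (2R,3S,3aR)-3a-allyl-7-hydroxy-5-methoxy-2-methyl-3-(3,4,5-trimethoxyphenyl)-3,3a-dihydro-1-benzofuran-6(2H)-one
Product: 18 (2R,3S,3aR)-3a-allyl-5,7-dimethoxy-2-methyl-3-(3,4,5-trimethoxyphenyl)-3,3a-dihydro-1-benzofuran-6(2H)-one
Conditions: MeI, K2CO3, acetone, rt
Reagents that add atoms: iodomethane (MeI), CI
Why: O-Methylation of the acidic enol OH of the 2-hydroxy-enone (diosphenol); 17 has no enolizable C–H, so C-alkylation should not compete.

Step 10
Reactants: 18 (2R,3S,3aR)-3a-allyl-5,7-dimethoxy-2-methyl-3-(3,4,5-trimethoxyphenyl)-3,3a-dihydro-1-benzofuran-6(2H)-one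
Product: 20 (2R,3S,3aS,5S)-3a-allyl-5,7-dimethoxy-2-methyl-3-(3,4,5-trimethoxyphenyl)-3,3a,4,5-tetrahydro-1-benzofuran-6(2H)-one (target), via C5-epimer 19 (not isolated)
Conditions: Cu(OAc)2 (5 mol %), 1,2-bis(diphenylphosphino)benzene (5 mol %), (EtO)2MeSiH, t-BuOH, toluene, rt; then DBU (20 mol %), CH2Cl2, rt
Reagents that add atoms: none
Why: Copper hydride conjugate reduction should deliver hydride to C4, the β-carbon of the simple enone arm, and not to C7a (vinylogous ester arm) or the isolated allyl group; protonation gives both C5 epimers and DBU equilibrates 19 to the 5S epimer, in which the C5 methoxy group is equatorial and trans to the axial allyl group at C3a (thermodynamic control).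

**Compound list**

1 | ethyl (S)-lactate | C[C@H](O)C(=O)OCC | starting material
2 | ethyl (2S)-2-[(tert-butyldimethylsilyl)oxy]propanoate | C[C@H](O[Si](C)(C)C(C)(C)C)C(=O)OCC | intermediate
3 | 3,4,5-trimethoxyphenylmagnesium bromide (THF solution) | COc1cc([Mg]Br)cc(OC)c1OC | starting material
4 | (2S)-2-[(tert-butyldimethylsilyl)oxy]propanal | C[C@H](O[Si](C)(C)C(C)(C)C)C=O | intermediate (not isolated)
5 | (2S)-2-[(tert-butyldimethylsilyl)oxy]-1-(3,4,5-trimethoxyphenyl)propan-1-ol (both C1 epimers) | C[C@H](O[Si](C)(C)C(C)(C)C)C(O)c1cc(OC)c(OC)c(OC)c1 | intermediate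
6 | 2,3-dihydroxy-4-methoxybenzaldehyde | COc1ccc(C=O)c(O)c1O | starting material
7 | allyl bromide | C=CCBr | starting material
8 | 3-(allyloxy)-2-hydroxy-4-methoxybenzaldehyde | COc1ccc(C=O)c(O)c1OCC=C | intermediate
9 | 3-(allyloxy)-2-{[(2S)-2-[(tert-butyldimethylsilyl)oxy]-1-(3,4,5-trimethoxyphenyl)propyl]oxy}-4-methoxybenzaldehyde (benzylic epimers) | C[C@H](O[Si](C)(C)C(C)(C)C)C(Oc1c(C=O)ccc(OC)c1OCC=C)c1cc(OC)c(OC)c(OC)c1 | intermediate
10 | 3-(allyloxy)-2-{[(2S)-2-[(tert-butyldimethylsilyl)oxy]-1-(3,4,5-trimethoxyphenyl)propyl]oxy}-4-methoxyphenyl formate (benzylic epimers) | C[C@H](O[Si](C)(C)C(C)(C)C)C(Oc1c(OC=O)ccc(OC)c1OCC=C)c1cc(OC)c(OC)c(OC)c1 | intermediate (not isolated)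
11 | 3-(allyloxy)-2-{[(2S)-2-hydroxy-1-(3,4,5-trimethoxyphenyl)propyl]oxy}-4-methoxyphenol (benzylic epimers) | C[C@H](O)C(Oc1c(O)ccc(OC)c1OCC=C)c1cc(OC)c(OC)c(OC)c1 | intermediate
12 | (3R)-8-(allyloxy)-7-methoxy-3-methyl-2-(3,4,5-trimethoxyphenyl)-2,3-dihydro-1,4-benzodioxine (C2 epimers of the dioxine, i.e. cis and trans) | C[C@H]1Oc2ccc(OC)c(OCC=C)c2OC1c1cc(OC)c(OC)c(OC)c1 | intermediate
13 | ortho-dienone: (3R)-7-allyl-7-methoxy-3-methyl-2-(3,4,5-trimethoxyphenyl)-2,3-dihydro-1,4-benzodioxin-8(7H)-one (epimer mixture) | C[C@H]1OC2=C(OC1c1cc(OC)c(OC)c(OC)c1)C(=O)C(CC=C)(OC)C=C2 | intermediate (not isolated)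
14 | para-dienone: (3R)-5-allyl-7-methoxy-3-methyl-2-(3,4,5-trimethoxyphenyl)-2,3-dihydro-1,4-benzodioxin-8(5H)-one (epimer mixture) | C[C@H]1OC2=C(OC1c1cc(OC)c(OC)c(OC)c1)C(=O)C(OC)=CC2CC=C | intermediate (not isolated)
15 | (3R)-5-allyl-7-methoxy-3-methyl-2-(3,4,5-trimethoxyphenyl)-2,3-dihydro-1,4-benzodioxin-8-ol (cis and trans) | C[C@H]1Oc2c(CC=C)cc(OC)c(O)c2OC1c1cc(OC)c(OC)c(OC)c1 | intermediate
16 | ring-opened benzylic cation: (2R)-2-(6-allyl-2,3-dihydroxy-4-methoxyphenoxy)-1-(3,4,5-trimethoxyphenyl)propan-1-ylium (tin-bound counter-ion omitted) | C[C@@H](Oc1c(CC=C)cc(OC)c(O)c1O)[CH+]c1cc(OC)c(OC)c(OC)c1 | intermediate (not isolated)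
17 | (2R,3S,3aR)-3a-allyl-7-hydroxy-5-methoxy-2-methyl-3-(3,4,5-trimethoxyphenyl)-3,3a-dihydro-1-benzofuran-6(2H)-one (3aR here is the same spatial arrangement as 3aS in the target; the descriptor changes because C4 is sp2) | C=CC[C@@]12C=C(OC)C(=O)C(O)=C1O[C@H](C)[C@H]2c1cc(OC)c(OC)c(OC)c1 | intermediate
18 | (2R,3S,3aR)-3a-allyl-5,7-dimethoxy-2-methyl-3-(3,4,5-trimethoxyphenyl)-3,3a-dihydro-1-benzofuran-6(2H)-one | C=CC[C@@]12C=C(OC)C(=O)C(OC)=C1O[C@H](C)[C@H]2c1cc(OC)c(OC)c(OC)c1 | intermediate
19 | (2R,3S,3aS,5R)-3a-allyl-5,7-dimethoxy-2-methyl-3-(3,4,5-trimethoxyphenyl)-3,3a,4,5-tetrahydro-1-benzofuran-6(2H)-one (C5-epimer) | C=CC[C@@]12C[C@@H](OC)C(=O)C(OC)=C1O[C@H](C)[C@H]2c1cc(OC)c(OC)c(OC)c1 | intermediate (not isolated)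
20 | (2R,3S,3aS,5S)-3a-allyl-5,7-dimethoxy-2-methyl-3-(3,4,5-trimethoxyphenyl)-3,3a,4,5-tetrahydro-1-benzofuran-6(2H)-one | C=CC[C@@]12C[C@H](OC)C(=O)C(OC)=C1O[C@H](C)[C@H]2c1cc(OC)c(OC)c(OC)c1 | target

**Step count and risks**

Total steps: 10. Longest linear sequence: 9 steps (1 → 2 → 5 → 9 → 11 → 12 → 15 → 17 → 18 → 20; steps 1, 2, 4, 5, 6, 7, 8, 9, 10).

Steps most likely to fail:

Step 8 (Proposed new method). What may go wrong:
- the cation returns to O7 faster than it closes on C3a, so the material rests on the benzodioxane side of the equilibrium;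
- loss of the C2 proton from the cation (enol ether formation, then hydrolysis to an arylacetone);
- acid-induced 1,2-shift of C3 or of the allyl group in the dienone (dienone–phenol rearrangement);
- closure with the aryl group endo (the 3a-epimer).

Fallback, known reactions only: the ring contraction is given up, the dioxane ring is opened first, O7 is capped and the cation is then generated irreversibly. It sets out from 12. EtSH (co-solvent) and BF3·OEt2 in CH2Cl2 at −20 °C should cleave the benzylic C3–O7 bond and trap the cation as the ring-opened ethyl thioether 2-(allyloxy)-6-{[(2R)-1-(ethylsulfanyl)-1-(3,4,5-trimethoxyphenyl)propan-2-yl]oxy}-3-methoxyphenol F1 (thioacidolysis-type ether cleavage). MeI and K2CO3 cap the freed O7–H to give the dimethoxy thioether F2. para-Claisen rearrangement under the conditions of step 7 gives the para-allyl phenol F3. MeOTf with 2,6-di-tert-butyl-4-methylpyridine in CH2Cl2 methylates sulfur to the benzylic sulfonium triflate F4, which on warming in hexafluoroisopropanol ionizes with loss of the dialkyl sulfide. The same planar cation now has no oxygen to return to and closes on C3a (alkylative ipso-Friedel–Crafts dearomatization of a para-substituted phenol); loss of the phenol proton gives 18 directly. The route is rejoined at 18; steps 7, 8 and 9 are replaced.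

Step 4. What may go wrong: elimination of the activated benzylic carbinol toward the enol silyl ether and slow attack by the doubly ortho-substituted phenol, so that little ether forms.

Fallback: the O7–C3 bond is made by epoxide opening, and C2 is set by catalysis instead of being bought. It sets out from 8. Commercial 3,4,5-trimethoxybenzaldehyde is converted by a Z-selective Wittig reaction (ethyltriphenylphosphonium bromide, KN(SiMe3)2, THF, −78 °C) into (Z)-1,2,3-trimethoxy-5-(prop-1-en-1-yl)benzene F5. Jacobsen epoxidation with (R,R)-N,N'-bis(3,5-di-tert-butylsalicylidene)-1,2-cyclohexanediaminomanganese chloride and NaOCl should give (2S,3R)-2-methyl-3-(3,4,5-trimethoxyphenyl)oxirane F6. The phenoxide of 8 (Cs2CO3, DMF, 70 °C) should open F6 at the benzylic carbon to the hydroxy ether 3-(allyloxy)-2-{[(2S)-2-hydroxy-1-(3,4,5-trimethoxyphenyl)propyl]oxy}-4-methoxybenzaldehyde F7, which already carries the free C2–OH. Baeyer–Villiger oxidation with mCPBA gives the aryl formate F8, and K2CO3 in MeOH cleaves it to 11. The route is rejoined at 11; steps 1, 2, 4 and 5 fall away.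

Step 10. What may go wrong: 1,2-reduction of the C6 ketone, or hydride attack on the vinylogous ester arm; sluggish addition to the α-methoxy enone; incomplete equilibration at C5.

Fallback: the hydride is replaced by a two-step conjugate reduction through a heteroatom adduct. It sets out from 18. Sodium benzeneselenolate (from PhSeSePh and NaBH4 in EtOH, buffered with AcOH before 18 is added) should add to C4 of the simple enone arm to give the 4-(phenylselanyl) ketone F9. Bu3SnH and AIBN in toluene at 80 °C remove selenium through the C4 radical; cyclization of this radical onto the allyl group would be 4-exo or 5-endo and should not compete. DBU then equilibrates C5 as in step 10, and the route comes back at 20.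

**Further compounds**

F1 | step 8 | 2-(allyloxy)-6-{[(2R)-1-(ethylsulfanyl)-1-(3,4,5-trimethoxyphenyl)propan-2-yl]oxy}-3-methoxyphenol (both epimers at the sulfur-bearing carbon) | C[C@@H](Oc1ccc(OC)c(OCC=C)c1O)C(SCC)c1cc(OC)c(OC)c(OC)c1
F2 | step 8 | 3-(allyloxy)-1-{[(2R)-1-(ethylsulfanyl)-1-(3,4,5-trimethoxyphenyl)propan-2-yl]oxy}-2,4-dimethoxybenzene (both epimers at the sulfur-bearing carbon) | C[C@@H](Oc1ccc(OC)c(OCC=C)c1OC)C(SCC)c1cc(OC)c(OC)c(OC)c1
F3 | step 8 | 4-allyl-3-{[(2R)-1-(ethylsulfanyl)-1-(3,4,5-trimethoxyphenyl)propan-2-yl]oxy}-2,6-dimethoxyphenol (both epimers at the sulfur-bearing carbon) | C[C@@H](Oc1c(CC=C)cc(OC)c(O)c1OC)C(SCC)c1cc(OC)c(OC)c(OC)c1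
F4 | step 8 | {(2R)-2-(6-allyl-3-hydroxy-2,4-dimethoxyphenoxy)-1-(3,4,5-trimethoxyphenyl)propyl}(ethyl)(methyl)sulfonium trifluoromethanesulfonate | C[C@@H](Oc1c(CC=C)cc(OC)c(O)c1OC)C([S+](C)CC)c1cc(OC)c(OC)c(OC)c1.[O-]S(=O)(=O)C(F)(F)F
F5 | step 4 | (Z)-1,2,3-trimethoxy-5-(prop-1-en-1-yl)benzene | C/C=C\c1cc(OC)c(OC)c(OC)c1
F6 | step 4 | (2S,3R)-2-methyl-3-(3,4,5-trimethoxyphenyl)oxirane | C[C@@H]1O[C@@H]1c1cc(OC)c(OC)c(OC)c1
F7 | step 4 | 3-(allyloxy)-2-{[(2S)-2-hydroxy-1-(3,4,5-trimethoxyphenyl)propyl]oxy}-4-methoxybenzaldehyde | C[C@H](O)C(Oc1c(C=O)ccc(OC)c1OCC=C)c1cc(OC)c(OC)c(OC)c1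
F8 | step 4 | 3-(allyloxy)-2-{[(2S)-2-hydroxy-1-(3,4,5-trimethoxyphenyl)propyl]oxy}-4-methoxyphenyl formate | C[C@H](O)C(Oc1c(OC=O)ccc(OC)c1OCC=C)c1cc(OC)c(OC)c(OC)c1
F9 | step 10 | (2R,3S)-3a-allyl-5,7-dimethoxy-2-methyl-4-(phenylselanyl)-3-(3,4,5-trimethoxyphenyl)-3,3a,4,5-tetrahydro-1-benzofuran-6(2H)-one (C3a as in the target; C4 and C5 epimer mixture) | C=CC[C@@]12C([Se]c3ccccc3)C(OC)C(=O)C(OC)=C1O[C@H](C)[C@H]2c1cc(OC)c(OC)c(OC)c1
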